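## Retrosynthetic overview

- GA55 ⇐ its methyl ester (thiolate dealkylation) ⇐ a 2β,3β-epoxy-1β-ol (C2–O reductive opening) ⇐ a 1β-hydroxy-2-ene (hydroxyl-directed epoxidation, which puts the 3β C–O bond back).
- Key disconnection: the C1–O bond, made by a suprafacial [3,3]-sigmatropic 1,3-transposition of the 3β-allylic alcohol of GA3 methyl ester (3β → 1β chirality transfer).
- Rings A, B, C, D and the γ-lactone, and eight of the nine stereocentres, are bought in gibberellic acid (GA3). No ring of the target is built; only a transient oxirane on ring A is formed and then opened.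

Assumption: gibberellic acid (GA3), a bulk fermentation product sold as a plant growth regulator, is taken as the cheap commercial chiral starting material; atom numbers and α/β follow gibberellane numbering.

## Route

Step 1
Reactants: 1 gibberellic acid (GA3)
Product: 2 GA3 methyl ester
Conditions: MeI, K2CO3, acetone, 20 °C
Reagents that add atoms: iodomethane, CI
Why: SN2 O-alkylation of the carboxylate masks the C7 acid for the Lewis-acidic steps that follow, while the secondary 3-OH and tertiary 13-OH are not alkylated under carbonate conditions and no stereocentre is touched.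

Step 2
Reactants: 2 GA3 methyl ester
Product: 5 1β-hydroxy-GA5 methyl ester, via 3β-perrhenate of GA3 methyl ester 3 (not isolated), via 1β-perrhenate of 1β-hydroxy-GA5 methyl ester 4 (not isolated)
Conditions: Ph3SiOReO3 (5 mol %), 4 Å MS, CH2Cl2/Et2O, −40 → 0 °C; recovered 2 resubmitted
Reagents that add atoms: none
Why: Rhenium-oxo-catalysed 1,3-transposition of an allylic alcohol: the allyl perrhenate of the 3β-alcohol undergoes a suprafacial [3,3]-sigmatropic shift across the β face, so the 3β C–O configuration is relayed into the new 1β C–O bond, and the equilibrium is expected to lean towards 5 because its olefin has one allylic C–O bond where the olefin of 2 has two (C3–OH and the C10 lactone oxygen).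

Step 3
Reactants: 5 1β-hydroxy-GA5 methyl ester
Product: 6 2β,3β-epoxy-1β-hydroxy-GA20 methyl ester
Conditions: VO(acac)2 (3 mol %), t-BuOOH (1.2 equiv, in decane), CH2Cl2, 0 °C
Reagents that add atoms: tert-butyl hydroperoxide, CC(C)(C)OO
Why: Hydroxyl-directed vanadium-catalysed epoxidation delivers oxygen syn to the pseudoaxial 1β-OH, which is also the open face of ring A opposite the lactone bridge, so the C3–O bond is re-created as β; the secondary cyclohexenol should react faster than the hindered bridgehead 13-ol/16-ene pair.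

Step 4
Reactants: 6 2β,3β-epoxy-1β-hydroxy-GA20 methyl ester
Product: 8 GA55 methyl ester, via 2α-iodo-GA55 methyl ester 7 (not isolated)
Conditions: MgI2 (2 equiv), PhMe/Et2O, −40 → 0 °C; then Bu3SnH, Et3B (cat.), air, 0 → 20 °C; H2O work-up
Reagents that add atoms: none
Why: Fürst–Plattner trans-diaxial epoxide opening: iodide attacks the magnesium-activated oxirane at C2 from the α face (C3 is neopentyl and its attack would need a boat), leaving the 3β C–O bond intact, and tin-hydride radical deiodination then removes the transient C2 stereocentre.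

Step 5
Reactants: 8 GA55 methyl ester
Product: 9 GA55
Conditions: NaSPr, HMPA, 20 °C; then aq. HCl to pH 3, 0 °C
Reagents that add atoms: none
Why: SN2 dealkylation of the methyl ester by the soft thiolate frees the acid without hydroxide, which would epimerise the β-hydroxy lactone at C3 by retro-aldol/aldol; no stereocentre is touched.

## Compound list

1 | gibberellic acid (GA3): 3β,13-dihydroxy-1,16-diene, 19→10α γ-lactone, 7-carboxylic acid | C=C1C[C@]23C[C@@]1(O)CC[C@H]2[C@@]12OC(=O)[C@@](C)([C@H]1[C@@H]3C(=O)O)[C@@H](O)C=C2 | starting material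
2 | GA3 methyl ester (methyl 7-oate of 1) | C=C1C[C@]23C[C@@]1(O)CC[C@H]2[C@@]12OC(=O)[C@@](C)([C@H]1[C@@H]3C(=O)OC)[C@@H](O)C=C2 | intermediate
3 | 3β-perrhenate of GA3 methyl ester (O–ReO3 on C3β, 1-ene; not isolated) | C=C1C[C@]23C[C@@]1(O)CC[C@H]2[C@@]12OC(=O)[C@@](C)([C@H]1[C@@H]3C(=O)OC)[C@@H](O[Re](=O)(=O)=O)C=C2 | intermediate
4 | 1β-perrhenate of 1β-hydroxy-GA5 methyl ester (O–ReO3 on C1β, 2-ene; not isolated) | C=C1C[C@]23C[C@@]1(O)CC[C@H]2[C@@]12OC(=O)[C@@](C)([C@H]1[C@@H]3C(=O)OC)C=C[C@H]2O[Re](=O)(=O)=O | intermediate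
5 | 1β-hydroxy-GA5 methyl ester: 1β,13-dihydroxy-2,16-diene, 19→10α lactone, no oxygen on C3 | C=C1C[C@]23C[C@@]1(O)CC[C@H]2[C@@]12OC(=O)[C@@](C)([C@H]1[C@@H]3C(=O)OC)C=C[C@H]2O | intermediate
6 | 2β,3β-epoxy-1β-hydroxy-GA20 methyl ester: β-oxirane across C2–C3, cis to the 1β-OH, 13-OH, 16-ene | C=C1C[C@]23C[C@@]1(O)CC[C@H]2[C@@]12OC(=O)[C@@](C)([C@H]1[C@@H]3C(=O)OC)[C@H]4O[C@H]4[C@H]2O | intermediate
7 | 2α-iodo-GA55 methyl ester: 2α-iodo-1β,3β,13-triol (not isolated) | C=C1C[C@]23C[C@@]1(O)CC[C@H]2[C@@]12OC(=O)[C@@](C)([C@H]1[C@@H]3C(=O)OC)[C@@H](O)[C@H](I)[C@H]2O | intermediate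
8 | GA55 methyl ester: 1β,3β,13-triol, C2 methylene, 16-ene | C=C1C[C@]23C[C@@]1(O)CC[C@H]2[C@@]12OC(=O)[C@@](C)([C@H]1[C@@H]3C(=O)OC)[C@@H](O)C[C@H]2O | intermediate
9 | GA55: 1β,3β,13-trihydroxy-16-ene, 19→10α lactone, 7-carboxylic acid | C=C1C[C@]23C[C@@]1(O)CC[C@H]2[C@@]12OC(=O)[C@@](C)([C@H]1[C@@H]3C(=O)O)[C@@H](O)C[C@H]2O | target

## Step count and risks

Total step count: 5. Longest linear sequence: 5 steps (1 → 2 → 5 → 6 → 8 → 9).

Stereocentres: C4, C5, C6, C8, C9, C10 and C13 are carried unchanged from GA3. C1 is set in step 2 by suprafacial transfer from C3. C3 is re-set in step 3 by delivery syn to the 1β-OH.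

The three steps most likely to fail:

Step 2. The position of the transposition equilibrium is not known in advance, and traces of perrhenic acid could attack the acid-labile 13-hydroxy-16-ene or the allylic lactone. The fallback is a Wharton transposition that sets out from 2 and comes back to the route at 5. MnO2 in CH2Cl2 oxidises the allylic 3β-alcohol of 2 to the 1-en-3-one 3-oxo-GA3 methyl ester F1. Buffered H2O2 (NaHCO3/Na2CO3, MeOH/THF, 0 °C) epoxidises the enone from the open β face to give 1β,2β-epoxy-3-oxo-GA20 methyl ester F2. Hydrazine hydrate with catalytic AcOH in MeOH forms the epoxy hydrazone of F2, F3, which is not isolated; it opens the oxirane and loses N2 to give 5, with the 1β C–O bond fixed by the epoxide.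

Step 3. The 13-hydroxy-16-ene is also an allylic alcohol and may be epoxidised in competition. The fallback replaces electrophilic oxidation by conjugate borylation; it sets out from 5 and comes back at 8. MnO2 oxidises 5 to the 2-en-1-one 1-oxo-GA5 methyl ester F4, which the isolated 16-ene cannot imitate. CuCl (5 mol %), NaOtBu, B2pin2 and MeOH in THF add boron to C3 from the β face to give 3β-(pinacolboryl)-1-oxo-GA20 methyl ester F5. NaBO3·4H2O in THF/H2O converts C–B into C–O with retention, giving 3β-hydroxy-1-oxo-GA20 methyl ester F6. LiBH(s-Bu)3 in THF at −78 °C should attack the C1 ketone from the equatorial α side, because the β face is screened by the axial 3β-alkoxide and the 5β-H, giving the 1β-alcohol 8.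

Step 4. Iodide has to approach C2 underneath ring A next to the lactone bridge, so the opening may be slow or leak to C3, and the Lewis acid may harm the 13-hydroxy-16-ene. The fallback lets a carbonyl group decide which C–O bond breaks; it sets out from 6 and comes back at 8. Dess–Martin periodinane in CH2Cl2 oxidises 6 to 2β,3β-epoxy-1-oxo-GA20 methyl ester F7. Na[PhSeB(OEt)3] (from PhSeSePh and NaBH4 in EtOH, with AcOH) cleaves only the Cα–O bond at C2 and gives the hydroxy ketone F6 described above. LiBH(s-Bu)3 at −78 °C then reduces it to 8 as before.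

## Further compounds

F1 | step 2 | 3-oxo-GA3 methyl ester (1-en-3-one) | C=C1C[C@]23C[C@@]1(O)CC[C@H]2[C@@]12OC(=O)[C@@](C)([C@H]1[C@@H]3C(=O)OC)C(=O)C=C2
F2 | step 2 | 1β,2β-epoxy-3-oxo-GA20 methyl ester | C=C1C[C@]23C[C@@]1(O)CC[C@H]2[C@@]12OC(=O)[C@@](C)([C@H]1[C@@H]3C(=O)OC)C(=O)[C@H]4O[C@H]42
F3 | step 2 | hydrazone of F2 at C3 (not isolated) | C=C1C[C@]23C[C@@]1(O)CC[C@H]2[C@@]12OC(=O)[C@@](C)([C@H]1[C@@H]3C(=O)OC)C(=NN)[C@H]4O[C@H]42
F4 | step 3 | 1-oxo-GA5 methyl ester (2-en-1-one) | C=C1C[C@]23C[C@@]1(O)CC[C@H]2[C@@]12OC(=O)[C@@](C)([C@H]1[C@@H]3C(=O)OC)C=CC2=O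
F5 | step 3 | 3β-(pinacolboryl)-1-oxo-GA20 methyl ester | C=C1C[C@]23C[C@@]1(O)CC[C@H]2[C@@]12OC(=O)[C@@](C)([C@H]1[C@@H]3C(=O)OC)[C@@H](B4OC(C)(C)C(C)(C)O4)CC2=O
F6 | step 3 | 3β-hydroxy-1-oxo-GA20 methyl ester | C=C1C[C@]23C[C@@]1(O)CC[C@H]2[C@@]12OC(=O)[C@@](C)([C@H]1[C@@H]3C(=O)OC)[C@@H](O)CC2=O
F7 | step 4 | 2β,3β-epoxy-1-oxo-GA20 methyl ester | C=C1C[C@]23C[C@@]1(O)CC[C@H]2[C@@]12OC(=O)[C@@](C)([C@H]1[C@@H]3C(=O)OC)[C@H]4O[C@H]4C2=O
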